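**Retrosynthetic overview**

1. Labels used throughout (cembrane): C1 = ring CH carrying C15(=C17H2)–C16(=O)O; C3 = carbinol; C4=C5 and C7=C8 = E-olefins; C11 = CH–OAc; C12 = C(Me)–O(lactone). The target is 1R,3R,11S,12R.
2. Target ⇐ CBS reduction of the C3 ketone ⇐ ε-lactone ring and C1 made last by a catalytic asymmetric intramolecular Rauhut–Currier reaction of a C12 acrylate onto the macrocyclic C1=C2–C3(=O) enone (C15–C1 bond; proposed new method).
3. The 14-membered carbocycle is formed before the lactone, by ring-closing metathesis at C1=C2 of a vinyl ketone (from a Weinreb amide) and a terminal vinyl group.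
4. C5–C6 by Stille coupling of the geranyl-type allylic acetate with an (E)-β-stannyl methacrylamide; C11/C12 oxygens from a Shi epoxidation (first stereocentres) followed by acid hydrolysis with inversion at C12.
5. C6–C13 is geranyl acetate (SeO2 oxidation at C13, bromide, allyl coupling for C14/C1). Ring order: macrocycle, then lactone.

Assumption: (E)-3-iodo-2-methylprop-2-enoic acid (6) is taken as a purchasable building block (otherwise two steps from diethyl methylmalonate and iodoform); both antipodes of the Shi ketone and of the phosphine catalyst are available.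

**Route**

Step 1
Reactants: 1 geranyl acetate
Product: 2 (2E,6E)-8-hydroxy-3,7-dimethylocta-2,6-dien-1-yl acetate
Conditions: SeO2 (10 mol %), t-BuOOH (70 % aq., 3 equiv), salicylic acid (10 mol %), CH2Cl2, 23 °C
Reagents that add atoms: tert-butyl hydroperoxide, CC(C)(C)OO
Why: Catalytic SeO2 allylic oxidation (ene reaction, then [2,3]-shift) hydroxylates the E-methyl of the distal, electron-rich olefin; the allylic acetate deactivates the proximal olefin.

Step 2
Reactants: 2 (2E,6E)-8-hydroxy-3,7-dimethylocta-2,6-dien-1-yl acetate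
Product: 3 (2E,6E)-8-bromo-3,7-dimethylocta-2,6-dien-1-yl acetate
Conditions: CBr4, PPh3, CH2Cl2, 0 °C
Reagents that add atoms: carbon tetrabromide, BrC(Br)(Br)Br
Why: Appel reaction, SN2 at the primary allylic carbinol under neutral conditions, so the olefin geometry and the acetate are untouched.

Step 3
Reactants: 3 (2E,6E)-8-bromo-3,7-dimethylocta-2,6-dien-1-yl acetate
Product: 4 (2E,6E)-3,7-dimethylundeca-2,6,10-trien-1-yl acetate
Conditions: allylSnBu3 (1.1 equiv), BnPdCl(PPh3)2 (3 mol %), ZnCl2 (10 mol %), THF, 60 °C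
Reagents that add atoms: allyltributylstannane, C=CC[Sn](CCCC)(CCCC)CCCC
Why: Stille allyl–allyl cross-coupling: Pd(0) ionises the allylic bromide much faster than the allylic acetate, C–C bond formation takes place at the unsubstituted C13 terminus with the 6E geometry kept, and the neutral tin reagent does not touch the ester.

Step 4
Reactants: 4 (2E,6E)-3,7-dimethylundeca-2,6,10-trien-1-yl acetate
Product: 5 (2E)-5-[(2S,3S)-3-(but-3-en-1-yl)-3-methyloxiran-2-yl]-3-methylpent-2-en-1-yl acetate
Conditions: ent-Shi ketone (L-fructose-derived, 30 mol %), Oxone, K2CO3, Bu4NHSO4 (cat.), MeCN/DMM/aq. borate–EDTA buffer (pH 10.5), 0 °C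
Reagents that add atoms: potassium peroxymonosulfate (Oxone), [K+].[O-]S(=O)(=O)OO
Why: Shi asymmetric epoxidation: the chiral dioxirane transfers oxygen through a spiro transition state to one face of the trisubstituted C11=C12 olefin, setting 11S,12S (first stereocentres); the acetate-deactivated C7=C8 olefin and the monosubstituted vinyl group do not react.

Step 5
Reactants: 6 (E)-3-iodo-2-methylprop-2-enoic acid
Product: 8 (E)-3-iodo-N-methoxy-N,2-dimethylprop-2-enamide, via (E)-3-iodo-2-methylprop-2-enoyl chloride 7 (not isolated)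
Conditions: (COCl)2, DMF (cat.), CH2Cl2, 0 → 23 °C; then MeNH(OMe)·HCl, pyridine, 0 °C
Reagents that add atoms: N,O-dimethylhydroxylamine hydrochloride, CNOC.Cl; oxalyl chloride, ClC(=O)C(=O)Cl (its chlorine is in 7 only)
Why: Acid chloride formation followed by Schotten–Baumann-type amidation gives the Weinreb amide without touching the vinyl iodide.

Step 6
Reactants: 8 (E)-3-iodo-N-methoxy-N,2-dimethylprop-2-enamide
Product: 9 (E)-N-methoxy-N,2-dimethyl-3-(tributylstannyl)prop-2-enamide
Conditions: (Bu3Sn)2 (1.2 equiv), PdCl2(PPh3)2 (3 mol %), toluene, 80 °C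
Reagents that add atoms: hexabutylditin, CCCC[Sn](CCCC)(CCCC)[Sn](CCCC)(CCCC)CCCC
Why: Pd-catalysed stannylation of a vinyl iodide with a ditin (Stille-type) proceeds with retention of the E geometry.

Step 7
Reactants: 5 (2E)-5-[(2S,3S)-3-(but-3-en-1-yl)-3-methyloxiran-2-yl]-3-methylpent-2-en-1-yl acetate; 9 (E)-N-methoxy-N,2-dimethyl-3-(tributylstannyl)prop-2-enamide
Product: 10 (2E,5E)-8-[(2S,3S)-3-(but-3-en-1-yl)-3-methyloxiran-2-yl]-N-methoxy-N,2,6-trimethylocta-2,5-dienamide
Conditions: Pd(dba)2 (5 mol %), LiCl (3 equiv), DMF, 40 °C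
Reagents that add atoms: none
Why: Stille coupling of an allylic acetate with a vinylstannane under neutral conditions joins C5–C6 at the primary allyl terminus with both olefin geometries retained, giving the skipped diene; the epoxide and the Weinreb amide are inert.

Step 8
Reactants: 10 (2E,5E)-8-[(2S,3S)-3-(but-3-en-1-yl)-3-methyloxiran-2-yl]-N-methoxy-N,2,6-trimethylocta-2,5-dienamide
Product: 11 (2E,5E,9S,10R)-9,10-dihydroxy-N-methoxy-N,2,6,10-tetramethyltetradeca-2,5,13-trienamide
Conditions: HClO4 (0.2 M aq.), THF, 0 °C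
Reagents that add atoms: water, O
Why: Acid-catalysed epoxide hydrolysis (borderline SN2): water attacks the tertiary C12 with inversion (12S → 12R) while C11 keeps its oxygen (11S); this regioselectivity preserves the ee because attack at C11 would give the enantiomer.

Step 9
Reactants: 11 (2E,5E,9S,10R)-9,10-dihydroxy-N-methoxy-N,2,6,10-tetramethyltetradeca-2,5,13-trienamide
Product: 12 (4E,7E,11S,12R)-11,12-dihydroxy-4,8,12-trimethylhexadeca-1,4,7,15-tetraen-3-one
Conditions: CH2=CHMgBr (3.5 equiv), THF, −20 → 0 °C; cold aq. NaHSO4 quench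
Reagents that add atoms: vinylmagnesium bromide, C=C[Mg]Br
Why: Weinreb ketone synthesis: the chelated tetrahedral adduct stops at the ketone stage and the vinyl ketone is released only on the cold acidic quench; two equivalents of Grignard reagent are consumed by the diol.

Step 10
Reactants: 12 (4E,7E,11S,12R)-11,12-dihydroxy-4,8,12-trimethylhexadeca-1,4,7,15-tetraen-3-one
Product: 13 (2E,5E,9S,10R,13E)-9,10-dihydroxy-2,6,10-trimethylcyclotetradeca-2,5,13-trien-1-one
Conditions: Hoveyda–Grubbs II (10 mol %), 1,4-benzoquinone (20 mol %), toluene (1 mM), 80 °C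
Reagents that add atoms: none
Why: Ring-closing metathesis between the terminal olefin and the vinyl ketone closes the 14-membered ring as the E-enone (C1=C2); the trisubstituted olefins are not engaged.

Step 11
Reactants: 13 (2E,5E,9S,10R,13E)-9,10-dihydroxy-2,6,10-trimethylcyclotetradeca-2,5,13-trien-1-one
Product: 14 (1S,4E,7E,10E,14R)-14-hydroxy-4,8,14-trimethyl-9-oxocyclotetradeca-4,7,10-trien-1-yl acetate
Conditions: Ac2O, pyridine, DMAP (cat.), CH2Cl2, 0 °C
Reagents that add atoms: acetic anhydride, CC(=O)OC(C)=O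
Why: Chemoselective acetylation of the secondary C11 hydroxyl over the tertiary C12 hydroxyl.

Step 12
Reactants: 14 (1S,4E,7E,10E,14R)-14-hydroxy-4,8,14-trimethyl-9-oxocyclotetradeca-4,7,10-trien-1-yl acetate
Product: 15 (1R,4E,7E,10E,14S)-14-(acetyloxy)-1,7,11-trimethyl-6-oxocyclotetradeca-4,7,10-trien-1-yl prop-2-enoate
Conditions: acryloyl chloride (5 equiv), i-Pr2NEt (8 equiv), DMAP (0.2 equiv), CH2Cl2, 0 → 35 °C
Reagents that add atoms: acryloyl chloride, C=CC(=O)Cl
Why: DMAP-catalysed acylation with excess acid chloride esterifies the hindered tertiary alcohol; with only an amine base at ≤35 °C the neighbouring acetate is not expected to migrate.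

Step 13
Reactants: 15 (1R,4E,7E,10E,14S)-14-(acetyloxy)-1,7,11-trimethyl-6-oxocyclotetradeca-4,7,10-trien-1-yl prop-2-enoate
Product: 16 3-dehydro derivative of the target (the target skeleton with a C3 ketone: 1R,11S,12R, 4E,7E, 11-OAc, α-methylene ε-lactone C16(=O)–O–C12)
Conditions: N-[1-(diphenylphosphanyl)-3-methylbutan-2-yl]-4-methylbenzenesulfonamide (20 mol %, as the single enantiomer that leads to 1R), CHCl3 (0.02 M), 0 → 25 °C
Reagents that add atoms: none
Why: Proposed new method: enantioselective intramolecular Rauhut–Currier lactonisation to a seven-membered ring – the phosphine adds reversibly to the unhindered acrylate β-carbon, the resulting ester enolate (C15), tethered through O–C12, closes 7-exo-trig onto C1 of the sulfonamide-N–H-bonded enone on its Re face (giving 1R, reinforced by the Thorpe–Ingold effect of quaternary C12), and proton transfer with β-elimination of the phosphine restores the C15=C17 methylene; the closest known reactions are phosphine-catalysed enantioselective Rauhut–Currier cyclisations of acrylate esters onto enones giving α-methylene-γ-butyrolactones (and of bis-enones to five- and six-membered rings), whereas ε-lactone formation, a macrocyclic cross-conjugated dienone acceptor and catalyst control relative to an existing C12 centre have not been shown.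

Step 14
Reactants: 16 3-dehydro derivative of the target
Product: 17 target
Conditions: (S)-Me-CBS oxazaborolidine (0.5 equiv), catecholborane (2 equiv), toluene, −78 °C
Reagents that add atoms: none
Why: Corey–Bakshi–Shibata reduction: with the alkenyl group as the large substituent the (S)-catalyst delivers hydride to give the 3R allylic alcohol under reagent control, and at −78 °C the α-methylene lactone and the acetate are not reduced.

**Compound list**

1 | geranyl acetate, (2E)-3,7-dimethylocta-2,6-dien-1-yl acetate | CC(=O)OC/C=C(\C)CCC=C(C)C | starting material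
2 | (2E,6E)-8-hydroxy-3,7-dimethylocta-2,6-dien-1-yl acetate | CC(=O)OC/C=C(\C)CC/C=C(\C)CO | intermediate
3 | (2E,6E)-8-bromo-3,7-dimethylocta-2,6-dien-1-yl acetate | CC(=O)OC/C=C(\C)CC/C=C(\C)CBr | intermediate
4 | (2E,6E)-3,7-dimethylundeca-2,6,10-trien-1-yl acetate | CC(=O)OC/C=C(\C)CC/C=C(\C)CCC=C | intermediate
5 | (2E)-5-[(2S,3S)-3-(but-3-en-1-yl)-3-methyloxiran-2-yl]-3-methylpent-2-en-1-yl acetate | CC(=O)OC/C=C(\C)CC[C@@H]1O[C@@]1(C)CCC=C | intermediate
6 | (E)-3-iodo-2-methylprop-2-enoic acid | C/C(=C\I)C(=O)O | starting material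
7 | (E)-3-iodo-2-methylprop-2-enoyl chloride | C/C(=C\I)C(Cl)=O | intermediate
8 | (E)-3-iodo-N-methoxy-N,2-dimethylprop-2-enamide | C/C(=C\I)C(=O)N(C)OC | intermediate
9 | (E)-N-methoxy-N,2-dimethyl-3-(tributylstannyl)prop-2-enamide | C/C(=C\[Sn](CCCC)(CCCC)CCCC)C(=O)N(C)OC | intermediate
10 | (2E,5E)-8-[(2S,3S)-3-(but-3-en-1-yl)-3-methyloxiran-2-yl]-N-methoxy-N,2,6-trimethylocta-2,5-dienamide | CON(C)C(=O)/C(C)=C/C/C=C(\C)CC[C@@H]1O[C@@]1(C)CCC=C | intermediate
11 | (2E,5E,9S,10R)-9,10-dihydroxy-N-methoxy-N,2,6,10-tetramethyltetradeca-2,5,13-trienamide | CON(C)C(=O)/C(C)=C/C/C=C(\C)CC[C@H](O)[C@](C)(O)CCC=C | intermediate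
12 | (4E,7E,11S,12R)-11,12-dihydroxy-4,8,12-trimethylhexadeca-1,4,7,15-tetraen-3-one | C=CC(=O)/C(C)=C/C/C=C(\C)CC[C@H](O)[C@](C)(O)CCC=C | intermediate
13 | (2E,5E,9S,10R,13E)-9,10-dihydroxy-2,6,10-trimethylcyclotetradeca-2,5,13-trien-1-one | O=C1/C(C)=C/C/C=C(\C)CC[C@H](O)[C@](C)(O)CC/C=C/1 | intermediate
14 | (1S,4E,7E,10E,14R)-14-hydroxy-4,8,14-trimethyl-9-oxocyclotetradeca-4,7,10-trien-1-yl acetate | O=C1/C(C)=C/C/C=C(\C)CC[C@H](OC(C)=O)[C@](C)(O)CC/C=C/1 | intermediate
15 | (1R,4E,7E,10E,14S)-14-(acetyloxy)-1,7,11-trimethyl-6-oxocyclotetradeca-4,7,10-trien-1-yl prop-2-enoate | O=C1/C(C)=C/C/C=C(\C)CC[C@H](OC(C)=O)[C@](C)(OC(=O)C=C)CC/C=C/1 | intermediate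
16 | 3-dehydro derivative of the target (C3 ketone; 1R,11S,12R; 4E,7E) | C=C1C(=O)O[C@]2(C)CC[C@@H]1CC(=O)/C(C)=C/C/C=C(\C)CC[C@@H]2OC(C)=O | intermediate
17 | target | C=C1C(=O)O[C@]2(C)CC[C@@H]1C[C@@H](O)/C(C)=C/C/C=C(\C)CC[C@@H]2OC(C)=O | target

**Step count and risks**

Total steps: 14. Longest linear sequence: 12 (steps 1–4 and 7–14, from geranyl acetate).

Most likely to fail, first: step 13, the new Rauhut–Currier lactonisation. The acrylate must reach the ester s-cis geometry needed for a seven-membered lactone, the catalyst must override any macrocycle bias at C1, and the zwitterionic intermediates could isomerise the skipped diene next to the C3 ketone. The fallback uses known chemistry, sets out from 14 and returns at 16. The tertiary alcohol of 14 is acylated with bromoacetyl bromide and pyridine to the bromoacetate F1. Heating with triethyl phosphite (Michaelis–Arbuzov) gives the diethylphosphonoacetate F2. Cs2CO3 in MeCN then triggers intramolecular Michael addition of the phosphonate-stabilised carbanion to C1, giving the α-phosphono ε-lactone F3 (C1 under substrate and thermodynamic control, C15 as a mixture). Horner–Wadsworth–Emmons methylenation of F3 with aqueous formaldehyde and K2CO3 installs the exocyclic methylene and delivers 16.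

Second: step 10, the macrocyclic RCM, where oligomerisation, a sluggish electron-poor vinyl ketone and Ru–H isomerisation of the skipped diene are the concerns. The fallback closes the ring at C5–C6 instead, sets out from 5 and 9 and returns at 13. Stannane 9 is treated with vinylmagnesium bromide to give (E)-2-methyl-1-(tributylstannyl)penta-1,4-dien-3-one F4. Cross-metathesis of the terminal olefin of 5 with the vinyl ketone of F4 (Hoveyda–Grubbs II) gives the linear epoxy dienone F5, which still carries the allylic acetate and the vinylstannane. An intramolecular Stille coupling of F5 (Pd(dba)2, LiCl, DMF, high dilution) gives the macrocyclic epoxy dienone F6, and HClO4 hydrolysis as in step 8 gives 13.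

Third: step 3, the allyl–allyl Stille coupling, which may give some branched product at C11, diene from β-hydride elimination, or reaction at the allylic acetate. The fallback sets out from 3 and returns at 4. Bromide 3 is treated with excess allylmagnesium bromide and catalytic Li2CuCl4 in THF at −78 → 0 °C, which displaces the bromide in an SN2 sense and deliberately cleaves the acetate, giving (2E,6E)-3,7-dimethylundeca-2,6,10-trien-1-ol F7. Re-acetylation of F7 (Ac2O, pyridine) gives 4.

Further compounds
F1 | step 13 | (1R,4E,7E,10E,14S)-14-(acetyloxy)-1,7,11-trimethyl-6-oxocyclotetradeca-4,7,10-trien-1-yl 2-bromoacetate | O=C1/C(C)=C/C/C=C(\C)CC[C@H](OC(C)=O)[C@](C)(OC(=O)CBr)CC/C=C/1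
F2 | step 13 | (1R,4E,7E,10E,14S)-14-(acetyloxy)-1,7,11-trimethyl-6-oxocyclotetradeca-4,7,10-trien-1-yl 2-(diethoxyphosphoryl)acetate | O=C1/C(C)=C/C/C=C(\C)CC[C@H](OC(C)=O)[C@](C)(OC(=O)CP(=O)(OCC)OCC)CC/C=C/1
F3 | step 13 | 15-(diethoxyphosphoryl)-17-nor analogue of 16 (α-phosphono ε-lactone, C15 epimers) | CCOP(=O)(OCC)C1C(=O)O[C@]2(C)CC[C@@H]1CC(=O)/C(C)=C/C/C=C(\C)CC[C@@H]2OC(C)=O
F4 | step 10 | (E)-2-methyl-1-(tributylstannyl)penta-1,4-dien-3-one | C=CC(=O)/C(C)=C/[Sn](CCCC)(CCCC)CCCC
F5 | step 10 | (2E)-3-methyl-5-{(2S,3S)-3-methyl-3-[(3E,6E)-6-methyl-5-oxo-7-(tributylstannyl)hepta-3,6-dien-1-yl]oxiran-2-yl}pent-2-en-1-yl acetate | CC(=O)OC/C=C(\C)CC[C@@H]1O[C@@]1(C)CC/C=C/C(=O)/C(C)=C/[Sn](CCCC)(CCCC)CCCC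
F6 | step 10 | 11,12-epoxide of the macrocyclic dienone (13 with the (11S,12S)-oxirane in place of the diol) | O=C1/C(C)=C/C/C=C(\C)CC[C@@H]2O[C@@]2(C)CC/C=C/1
F7 | step 3 | (2E,6E)-3,7-dimethylundeca-2,6,10-trien-1-ol | OC/C=C(\C)CC/C=C(\C)CCC=C
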